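**Plan**

- Retrosynthetic cuts, in order: (i) the C–O and C–Br bonds of the 7-oxabicyclo[2.2.1]heptane (transannular bromoetherification of a 4-methylcyclohex-3-en-1-ol); (ii) its ring C=C (metathesis) and the carbinol–allyl bond; (iii) the side-chain CH2–CH2 bond (enolate alkylation); (iv) in the carbocycle, the C–Br bond together with the CH2–CHBr ring connectivity.
- Enabling feature: in the bromocyclohexane the CHBr carbon lies 1,4 to the ring carbon that bears the oxabicycle and is flanked by CMe2 and a CH2. A cation at that 1-position is therefore the homoallyl partner of a 4,4-dimethylbicyclo[3.1.0]hex-2-yl (cyclopropylcarbinyl) cation whose cyclopropane CH2 is that ring CH2. Bromide opening of the zero bridge makes the neopentyl C–Br bond without an SN2 step.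
- Forward order: cyclopentenone → bicyclo[3.1.0]hexanone → ethynyl carbinol → HBr ring expansion to the 4-bromocyclohexene → methyl ketone → hydrogenation → chain extension → allylation → ring-closing metathesis (second six-membered ring) → bromoetherification (oxygen bridge).
- Stereochemistry: CBS reduction and OH-directed cyclopropanation fix the cyclopropane; invertive bromide opening transfers this to C–Br. The ring CH and the tertiary carbinol are each set by catalyst control. The last two centres (C–Me bridgehead, endo CHBr) follow from anti, transannular bromoetherification.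

Key step: step 5

Remark: the configuration at C2 of 6 is inconsequential because that carbon becomes sp2 in step 5; 6 is drawn as the epimer expected from attack anti to the cyclopropane.

**Route**

Step 1
Reactants: 1 4,4-dimethylcyclopent-2-en-1-one
Product: 2 (1S)-4,4-dimethylcyclopent-2-en-1-ol
Conditions: (R)-Me-CBS (10 mol %), catecholborane, toluene, −78 °C; aq. NaOH work-up
Reagents that add atoms: none
Why: Corey–Bakshi–Shibata reduction; 1,2-hydride delivery in the ketone–oxazaborolidine–borane complex, with the alkene flank acting as the large group, should set C1 as (S) and with it the absolute configuration of the carbocycle.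

Step 2
Reactants: 2 (1S)-4,4-dimethylcyclopent-2-en-1-ol
Product: 3 (1R,2S,5S)-4,4-dimethylbicyclo[3.1.0]hexan-2-ol
Conditions: Et2Zn, CH2I2, CH2Cl2, 0 °C → rt
Reagents that add atoms: diiodomethane, ICI
Why: Hydroxyl-directed Simmons–Smith cyclopropanation (Furukawa variant); the zinc alkoxide should deliver CH2 to the alkene face syn to OH, fixing both ring-fusion centres.

Step 3
Reactants: 3 (1R,2S,5S)-4,4-dimethylbicyclo[3.1.0]hexan-2-ol
Product: 4 (1R,5S)-4,4-dimethylbicyclo[3.1.0]hexan-2-one
Conditions: Dess–Martin periodinane, NaHCO3, CH2Cl2, 0 °C → rt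
Reagents that add atoms: none
Why: Buffered Dess–Martin oxidation of a secondary cyclopropyl carbinol should leave the acid-sensitive cyclopropane and its two stereocentres untouched.

Step 4
Reactants: 4 (1R,5S)-4,4-dimethylbicyclo[3.1.0]hexan-2-one; 5 ethynylmagnesium bromide
Product: 6 (1R,2S,5S)-2-ethynyl-4,4-dimethylbicyclo[3.1.0]hexan-2-ol
Conditions: THF, 0 °C; aq. NH4Cl
Reagents that add atoms: ethynylmagnesium bromide (5), C#C[Mg]Br
Why: 1,2-Addition of an alkynyl Grignard reagent to the cyclopropyl ketone, expected from the face anti to the cyclopropane; the ethynyl group is both the later acetyl carbon pair and a cation-stabilising substituent for step 5.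

Step 5
Reactants: 6 (1R,2S,5S)-2-ethynyl-4,4-dimethylbicyclo[3.1.0]hexan-2-ol
Product: 8 (4S)-4-bromo-1-ethynyl-5,5-dimethylcyclohex-1-ene, via cyclopropylcarbinyl cation 7 (not isolated)
Conditions: 48 % aq. HBr, Et2O, −10 → 0 °C
Reagents that add atoms: hydrogen bromide, Br
Why: Ionisation of the tertiary propargylic alcohol gives cyclopropylcarbinyl cation 7; bromide then attacks C5 from the side opposite to C1 as the C1–C5 bond becomes the C1=C2 π-bond (cyclopropylcarbinyl-to-homoallyl rearrangement with halide capture, as in the Julia olefin synthesis and in the thujyl → terpinen-4-yl ring expansion). No ring is closed: the cyclohexene arises by opening the zero bridge of the bicyclo[3.1.0]hexane, so the cyclopropane CH2 is inserted into the former five-membered ring. The only new stereocentre, C4–Br, forms with inversion at the former C5 and is therefore dictated by the cyclopropane configuration from steps 1–2, while C2 becomes sp2. The step needs cleavage of the internal (C1–C5) rather than the external (C1–C6) bond, and capture at C5 rather than at C2 or the alkyne terminus. Internal cleavage places the developing charge on a secondary carbon next to the quaternary centre instead of on a primary one and releases the strain of both small rings, while capture at the tertiary propargylic position should be reversible under HBr, leaving the homoallylic bromide as the sink. The neopentyl secondary bromide is thus made without an SN2 displacement beside the gem-dimethyl group.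

Step 6
Reactants: 8 (4S)-4-bromo-1-ethynyl-5,5-dimethylcyclohex-1-ene
Product: 9 1-[(4S)-4-bromo-5,5-dimethylcyclohex-1-en-1-yl]ethan-1-one
Conditions: (Ph3P)AuNTf2 (2 mol %), H2O, 1,4-dioxane, 60 °C
Reagents that add atoms: water, O
Why: Gold(I)-catalysed Markovnikov hydration of a terminal, alkene-conjugated alkyne should give the methyl enone without touching the homoallylic bromide.

Step 7
Reactants: 9 1-[(4S)-4-bromo-5,5-dimethylcyclohex-1-en-1-yl]ethan-1-one
Product: 10 1-[(1S,4S)-4-bromo-3,3-dimethylcyclohexyl]ethan-1-one
Conditions: H2 (50 bar), [Ir(cod)(tBu-PHOX)]BArF (2 mol %, antipode that adds H2 cis to Br), CH2Cl2, rt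
Reagents that add atoms: none
Why: Catalyst-controlled asymmetric hydrogenation of an α-branched, trisubstituted enone; the ligand antipode is chosen so that H2 adds to the ring face cis to bromine, giving the trans-1,4 ketone, because the remote C4 centre exerts little bias of its own.

Step 8
Reactants: 10 1-[(1S,4S)-4-bromo-3,3-dimethylcyclohexyl]ethan-1-one; 11 3-bromo-2-methylprop-1-ene
Product: 13 1-[(1S,4S)-4-bromo-3,3-dimethylcyclohexyl]-4-methylpent-4-en-1-one, via lithium enolate 12 (not isolated)
Conditions: LDA, THF, −78 °C; then 11, DMPU, −78 → −30 °C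
Reagents that add atoms: 3-bromo-2-methylprop-1-ene (11), CC(=C)CBr
Why: Kinetic deprotonation at the methyl group and SN2 alkylation of the terminal enolate by an allylic bromide; the hindered methine α-hydrogen should not be removed at −78 °C, so the ring centre is kept.

Step 9
Reactants: 13 1-[(1S,4S)-4-bromo-3,3-dimethylcyclohexyl]-4-methylpent-4-en-1-one; 14 2-allyl-4,4,5,5-tetramethyl-1,3,2-dioxaborolane
Product: 15 (4S)-4-[(1S,4S)-4-bromo-3,3-dimethylcyclohexyl]-7-methylocta-1,7-dien-4-ol
Conditions: CuF2·2H2O (3 mol %), iPr-DuPHOS (6 mol %, antipode for Si-face attack), La(OiPr)3 (4.5 mol %), DMF, −40 °C; aq. work-up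
Reagents that add atoms: 2-allyl-4,4,5,5-tetramethyl-1,3,2-dioxaborolane (14), C=CCB1OC(C)(C)C(C)(C)O1
Why: Catalytic enantioselective allylboration of a ketone through a cyclic six-membered transition state; the chiral copper catalyst delivers allyl to the Si face to give the (4S) carbinol, since the neighbouring ring centre has two near-identical CH2 flanks and gives no substrate induction.

Step 10
Reactants: 15 (4S)-4-[(1S,4S)-4-bromo-3,3-dimethylcyclohexyl]-7-methylocta-1,7-dien-4-ol
Product: 16 (1S)-1-[(1S,4S)-4-bromo-3,3-dimethylcyclohexyl]-4-methylcyclohex-3-en-1-ol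
Conditions: Grubbs second-generation catalyst (5 mol %), CH2Cl2, 40 °C
Reagents that add atoms: none
Why: Ring-closing metathesis between the monosubstituted and the 1,1-disubstituted alkene should close the trisubstituted cyclohexene with loss of ethene; no stereocentre is touched.

Step 11
Reactants: 16 (1S)-1-[(1S,4S)-4-bromo-3,3-dimethylcyclohexyl]-4-methylcyclohex-3-en-1-ol
Product: 17 (1R,2R,4S)-2-bromo-4-[(1S,4S)-4-bromo-3,3-dimethylcyclohexyl]-1-methyl-7-oxabicyclo[2.2.1]heptane
Conditions: NBS, CH2Cl2, 0 °C
Reagents that add atoms: N-bromosuccinimide, O=C1CCC(=O)N1Br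
Why: Transannular bromoetherification: bromonium formation on the ring alkene and Markovnikov attack of the tertiary hydroxyl at the methyl-bearing carbon through a boat should close the oxygen bridge. Oxygen and bromine add anti, so bromine is endo, and both new centres follow from the carbinol centre.

**Compound list**

1 | 4,4-dimethylcyclopent-2-en-1-one | O=C1C=CC(C)(C)C1 | starting material
2 | (1S)-4,4-dimethylcyclopent-2-en-1-ol | O[C@@H]1C=CC(C)(C)C1 | intermediate
3 | (1R,2S,5S)-4,4-dimethylbicyclo[3.1.0]hexan-2-ol (OH cis to the cyclopropane CH2) | O[C@H]1CC(C)(C)[C@H]2C[C@@H]12 | intermediate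
4 | (1R,5S)-4,4-dimethylbicyclo[3.1.0]hexan-2-one | O=C1CC(C)(C)[C@H]2C[C@@H]12 | intermediate
5 | ethynylmagnesium bromide | C#C[Mg]Br | starting material
6 | (1R,2S,5S)-2-ethynyl-4,4-dimethylbicyclo[3.1.0]hexan-2-ol | C#C[C@]1(O)CC(C)(C)[C@H]2C[C@@H]12 | intermediate
7 | 2-ethynyl-4,4-dimethylbicyclo[3.1.0]hexan-2-ylium (cyclopropylcarbinyl cation) | C#C[C+]1CC(C)(C)[C@H]2C[C@@H]12 | intermediate
8 | (4S)-4-bromo-1-ethynyl-5,5-dimethylcyclohex-1-ene | C#CC1=CC[C@H](Br)C(C)(C)C1 | intermediate
9 | 1-[(4S)-4-bromo-5,5-dimethylcyclohex-1-en-1-yl]ethan-1-one | CC(=O)C1=CC[C@H](Br)C(C)(C)C1 | intermediate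
10 | 1-[(1S,4S)-4-bromo-3,3-dimethylcyclohexyl]ethan-1-one (acetyl and Br trans) | CC(=O)[C@H]1CC[C@H](Br)C(C)(C)C1 | intermediate
11 | 3-bromo-2-methylprop-1-ene | CC(=C)CBr | starting material
12 | lithium 1-[(1S,4S)-4-bromo-3,3-dimethylcyclohexyl]ethen-1-olate | C=C(O[Li])[C@H]1CC[C@H](Br)C(C)(C)C1 | intermediate
13 | 1-[(1S,4S)-4-bromo-3,3-dimethylcyclohexyl]-4-methylpent-4-en-1-one | CC(=C)CCC(=O)[C@H]1CC[C@H](Br)C(C)(C)C1 | intermediate
14 | 2-allyl-4,4,5,5-tetramethyl-1,3,2-dioxaborolane | C=CCB1OC(C)(C)C(C)(C)O1 | starting material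
15 | (4S)-4-[(1S,4S)-4-bromo-3,3-dimethylcyclohexyl]-7-methylocta-1,7-dien-4-ol | C=CC[C@@](O)(CCC(C)=C)[C@H]1CC[C@H](Br)C(C)(C)C1 | intermediate
16 | (1S)-1-[(1S,4S)-4-bromo-3,3-dimethylcyclohexyl]-4-methylcyclohex-3-en-1-ol | CC1=CC[C@@](O)(CC1)[C@H]2CC[C@H](Br)C(C)(C)C2 | intermediate
17 | (1R,2R,4S)-2-bromo-4-[(1S,4S)-4-bromo-3,3-dimethylcyclohexyl]-1-methyl-7-oxabicyclo[2.2.1]heptane | CC1(C)C[C@@H]([C@@]23CC[C@@](C)(O2)[C@H](Br)C3)CC[C@@H]1Br | target

**Step count and risks**

Total step count: 11. Longest linear sequence: 11 steps (1 → 17).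

Steps most likely to fail:

1. Step 5. The cation may be diverted: cleavage of the external cyclopropane bond (bromide at the cyclopropane CH2), capture at the propargylic or allenyl position, or a 1,2-methyl shift once charge builds up beside the quaternary carbon. The fallback separates ring expansion from C–Br formation. It sets out from 6: acid-catalysed homoallylic ring expansion with water as the nucleophile under thermodynamic control (cat. HClO4, aq. 1,4-dioxane) should give (1S)-4-ethynyl-6,6-dimethylcyclohex-3-en-1-ol F1. Mesylation (MsCl, Et3N, CH2Cl2) gives (1S)-4-ethynyl-6,6-dimethylcyclohex-3-en-1-yl methanesulfonate F2. Treatment with LiBr in acetone should then introduce bromide with net retention through participation of the ring π-bond (homoallyl/cyclopropylcarbinyl cation, as in cholesteryl sulfonates), direct SN2 being blocked by the gem-dimethyl group. The sequence comes back to the route at 8.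

2. Step 7. Facial selectivity may be poor, because the substrate has no useful bias and the catalyst has to overrule whatever bias the half-chair has; the trans and cis ketones are also expected to be close in energy, so equilibration alone cannot correct a poor ratio. The fallback sets out from 9: non-selective hydrogenation (H2, Pd/C, EtOAc) would give 10 together with its epimer 1-[(1R,4S)-4-bromo-3,3-dimethylcyclohexyl]ethan-1-one F3. The two are separated by chromatography, and F3 is returned to the pool by base-mediated epimerisation at the acyl-bearing carbon (DBU, CH2Cl2) followed by re-separation. The sequence comes back to the route at 10.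

3. Step 9. Discrimination between the two alkyl flanks of a dialkyl ketone (α-branched ring against a primary chain) may be insufficient, giving both carbinol epimers. The fallback replaces ketone allylation by a Sharpless epoxidation and two epoxide openings. It sets out from 10:
   - Corey–Chaykovsky methylenation (Me3S+ I−, n-BuLi, THF) should give 2-[(1S,4S)-4-bromo-3,3-dimethylcyclohexyl]-2-methyloxirane F4 as an epimer mixture.
   - Isomerisation with diethylaluminium 2,2,6,6-tetramethylpiperidide (removal of a methyl proton) gives 2-[(1S,4S)-4-bromo-3,3-dimethylcyclohexyl]prop-2-en-1-ol F5.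
   - Sharpless asymmetric epoxidation (Ti(OiPr)4, L-(+)-DET, TBHP, 4 Å MS, −20 °C) sets the quaternary C–O centre under reagent control and should give [(2S)-2-[(1S,4S)-4-bromo-3,3-dimethylcyclohexyl]oxiran-2-yl]methanol F6.
   - Vinylmagnesium bromide with catalytic CuI opens the oxirane at its CH2 to give (2S)-2-[(1S,4S)-4-bromo-3,3-dimethylcyclohexyl]pent-4-ene-1,2-diol F7.
   - Selective tosylation of the primary hydroxyl (TsCl, pyridine) gives (2S)-2-[(1S,4S)-4-bromo-3,3-dimethylcyclohexyl]-2-hydroxypent-4-en-1-yl 4-methylbenzenesulfonate F8.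
   - K2CO3 in MeOH closes (2S)-2-[(1S,4S)-4-bromo-3,3-dimethylcyclohexyl]-2-(prop-2-en-1-yl)oxirane F9.
   - 2-Methylallylmagnesium chloride with catalytic CuI opens F9 at its CH2.

   The sequence comes back to the route at 15.

Further compounds
F1 | step 5 | (1S)-4-ethynyl-6,6-dimethylcyclohex-3-en-1-ol | C#CC1=CC[C@H](O)C(C)(C)C1
F2 | step 5 | (1S)-4-ethynyl-6,6-dimethylcyclohex-3-en-1-yl methanesulfonate | C#CC1=CC[C@H](OS(C)(=O)=O)C(C)(C)C1
F3 | step 7 | 1-[(1R,4S)-4-bromo-3,3-dimethylcyclohexyl]ethan-1-one | CC(=O)[C@@H]1CC[C@H](Br)C(C)(C)C1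
F4 | step 9 | 2-[(1S,4S)-4-bromo-3,3-dimethylcyclohexyl]-2-methyloxirane (both oxirane epimers) | CC1(CO1)[C@H]2CC[C@H](Br)C(C)(C)C2
F5 | step 9 | 2-[(1S,4S)-4-bromo-3,3-dimethylcyclohexyl]prop-2-en-1-ol | C=C(CO)[C@H]1CC[C@H](Br)C(C)(C)C1
F6 | step 9 | [(2S)-2-[(1S,4S)-4-bromo-3,3-dimethylcyclohexyl]oxiran-2-yl]methanol | OC[C@]1(CO1)[C@H]2CC[C@H](Br)C(C)(C)C2
F7 | step 9 | (2S)-2-[(1S,4S)-4-bromo-3,3-dimethylcyclohexyl]pent-4-ene-1,2-diol | C=CC[C@@](O)(CO)[C@H]1CC[C@H](Br)C(C)(C)C1
F8 | step 9 | (2S)-2-[(1S,4S)-4-bromo-3,3-dimethylcyclohexyl]-2-hydroxypent-4-en-1-yl 4-methylbenzenesulfonate | C=CC[C@@](O)(COS(=O)(=O)c1ccc(C)cc1)[C@H]2CC[C@H](Br)C(C)(C)C2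
F9 | step 9 | (2S)-2-[(1S,4S)-4-bromo-3,3-dimethylcyclohexyl]-2-(prop-2-en-1-yl)oxirane | C=CC[C@@]1(CO1)[C@H]2CC[C@H](Br)C(C)(C)C2
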